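**Strategy.** Each gallocatechin unit is disconnected across ring C at O1–C8a and C3–C4: a formal (3+3) annulation that exploits the 1,3-relationship of the ring A carbon C8a and the benzylic C4 (both on C4a) and pairs it with the ambident enolate O1–C2=C3 of a ring B acetophenone. In one operation the enolate is C-benzylated by 2,4,6-trifluorobenzyl bromide (C3–C4) and then O-arylated by SNAr at an ortho C–F (O1–C8a), giving an achiral flav-2-ene. Fluoride-to-benzyloxy exchange, asymmetric hydroboration (C2, C3) and C4 oxidation give one electrophile, used twice for the 4α→8 bonds, first to benzylated (+)-catechin, then to the dimer; deprotection follows.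

Key step: step 2

Remark: flavan numbering is used (O1, C2, C3, C4, C4a, C5 to C8, C8a; ring A benzo, ring B 2-aryl, ring C pyran), and the facial sense of monoisopinocampheylborane from (+)-α-pinene in step 4 is assumed by analogy with 1-arylcycloalkenes, which give the (S)-carbinol; if the sense proves opposite, the borane from (−)-α-pinene is used.

Step 1
Reactants: 1 3',4',5'-trihydroxyacetophenone
Product: 2 3',4',5'-tris(benzyloxy)acetophenone
Conditions: BnBr, K2CO3, DMF, 60 °C
Reagents that add atoms: benzyl bromide, BrCc1ccccc1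
Why: Williamson ether synthesis: the three phenoxides formed with K2CO3 are alkylated by benzyl bromide, while the far less acidic methyl ketone is not touched.

Step 2
Reactants: 2 3',4',5'-tris(benzyloxy)acetophenone; 3 2,4,6-trifluorobenzyl bromide
Product: 5 2-[3,4,5-tris(benzyloxy)phenyl]-5,7-difluoro-4H-chromene, via trifluorophenyl ketone 4 (not isolated)
Conditions: KN(SiMe3)2 (1.05 equiv), THF, −78 °C, then 3, −78 to 0 °C; then KN(SiMe3)2 (1.1 equiv), DMPU, 65 °C, one pot
Reagents that add atoms: none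
Why: The potassium enolate of 2 displaces bromide from 3 in an SN2 C-benzylation that forms C3–C4 and gives ketone 4; the second portion of base regenerates the conjugated (Z)-enolate, whose oxygen adds to an ortho C–F carbon and expels fluoride through a Meisenheimer intermediate (addition–elimination SNAr), forming O1–C8a. The closest known reaction types are the domino C-benzylation/intramolecular O-arylation of enolates with 2-halobenzyl halides to 4H-chromenes and the cyclisation of enolate oxygen onto fluoroarenes. Ring C closes in a six-membered mode, by exo attack of the enolate oxygen on the trigonal C8a with the negative charge delocalised into ring A. No stereocentre is formed: the product is the achiral flav-2-ene, whose C2=C3 enol ether is the handle for the asymmetric hydroboration in step 4. The step needs C- over O-alkylation and mono- over dialkylation (soft benzylic bromide, one equivalent of base at −78 °C before the second portion), O- over C-arylation (C-attack would require a four-membered ring, and the Z-enolate favoured for aryl alkyl ketones holds O1 syn to C4), and ortho over para fluoride (only the two homotopic ortho fluorines are within reach, each activated inductively by two meta fluorines).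

Step 3
Reactants: 5 2-[3,4,5-tris(benzyloxy)phenyl]-5,7-difluoro-4H-chromene
Product: 6 5,7-bis(benzyloxy)-2-[3,4,5-tris(benzyloxy)phenyl]-4H-chromene
Conditions: BnOH, KN(SiMe3)2, NMP, 130 °C
Reagents that add atoms: benzyl alcohol, OCc1ccccc1
Why: Twofold intermolecular SNAr (addition–elimination) by potassium benzyloxide on the ring A fluorides, a known reaction of non-activated fluoroarenes in dipolar aprotic solvents at high temperature; the first exchange is helped by the remaining meta fluorine, the enol ether and benzyl ethers are inert to alkoxide, and deprotonation at C4 is disfavoured because it would give an 8π pyranyl anion.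

Step 4
Reactants: 6 5,7-bis(benzyloxy)-2-[3,4,5-tris(benzyloxy)phenyl]-4H-chromene
Product: 8 (2R,3S)-5,7,3',4',5'-penta-O-benzylgallocatechin, via isopinocampheylborane 7 (not isolated)
Conditions: IpcBH2 [from (+)-α-pinene], THF, −25 °C; then NaOH, H2O2, 0 °C to rt
Reagents that add atoms: monoisopinocampheylborane, C[C@H]1[C@H](B)C[C@@H]2C[C@H]1C2(C)C (boron and isopinocampheyl group carried in 7 only); hydrogen peroxide, OO
Why: Asymmetric hydroboration–oxidation of a trisubstituted enol ether: boron adds to C3 (β to O1, remote from the aryl-bearing C2) and hydrogen to C2 from the same face, so 2-aryl and 3-OH end up trans, the chiral borane selects the face that gives (2R,3S), and oxidation of the C–B bond proceeds with retention.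

Step 5
Reactants: 8 (2R,3S)-5,7,3',4',5'-penta-O-benzylgallocatechin
Product: 9 (2R,3S,4S)-5,7-bis(benzyloxy)-4-(2-ethoxyethoxy)-2-[3,4,5-tris(benzyloxy)phenyl]chroman-3-ol
Conditions: DDQ, HOCH2CH2OEt, CH2Cl2, rt
Reagents that add atoms: 2-ethoxyethanol, CCOCCO
Why: DDQ oxidation of the benzylic C4–H activated by the 5,7-dialkoxy ring A (hydride abstraction to a quinone-methide-type cation) and capture by 2-ethoxyethanol, expected mainly cis to the 3-OH (4S); the C4 configuration is erased again in the coupling steps, so its control is not critical.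

Step 6
Reactants: 9 (2R,3S,4S)-5,7-bis(benzyloxy)-4-(2-ethoxyethoxy)-2-[3,4,5-tris(benzyloxy)phenyl]chroman-3-ol
Product: 10 (2R,3S,4S)-5,7-bis(benzyloxy)-4-(2-ethoxyethoxy)-2-[3,4,5-tris(benzyloxy)phenyl]chroman-3-yl acetate
Conditions: Ac2O, pyridine, DMAP (cat.), CH2Cl2, rt
Reagents that add atoms: acetic anhydride, CC(=O)OC(C)=O
Why: DMAP-catalysed acylation of the secondary 3-OH installs the participating group needed for 3,4-trans selectivity in steps 8 and 9.

Step 7
Reactants: 11 (+)-catechin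
Product: 12 5,7,3',4'-tetra-O-benzyl-(+)-catechin
Conditions: BnBr, K2CO3, DMF, rt
Reagents that add atoms: benzyl bromide, BrCc1ccccc1
Why: Williamson ether synthesis with the weak base K2CO3 benzylates the four phenols and leaves the aliphatic 3-OH free.

Step 8
Reactants: 10 (2R,3S,4S)-5,7-bis(benzyloxy)-4-(2-ethoxyethoxy)-2-[3,4,5-tris(benzyloxy)phenyl]chroman-3-yl acetate; 12 5,7,3',4'-tetra-O-benzyl-(+)-catechin
Product: 13 3-O-acetyl-5,7,3',4',5'-penta-O-benzylgallocatechin-(4α→8)-5,7,3',4'-tetra-O-benzylcatechin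
Conditions: Me3SiOTf (cat.), CH2Cl2, −78 °C, excess 12
Reagents that add atoms: none
Why: Lewis-acid-promoted Friedel–Crafts flavanylation: Me3SiOTf ionises the 4-alkoxy group, the 3-acetate bridges the C4 cation on its own face (acetoxonium), and C8 of 12, the most nucleophilic ring A position, attacks from the opposite face to give the 3,4-trans (4α) interflavan bond, while excess 12 suppresses oligomerisation.

Step 9
Reactants: 10 (2R,3S,4S)-5,7-bis(benzyloxy)-4-(2-ethoxyethoxy)-2-[3,4,5-tris(benzyloxy)phenyl]chroman-3-yl acetate; 13 3-O-acetyl-5,7,3',4',5'-penta-O-benzylgallocatechin-(4α→8)-5,7,3',4'-tetra-O-benzylcatechin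
Product: 14 3-O-acetyl-penta-O-benzylgallocatechin-(4α→8)-3-O-acetyl-penta-O-benzylgallocatechin-(4α→8)-tetra-O-benzylcatechin
Conditions: Me3SiOTf (cat.), CH2Cl2, −78 °C, excess 13
Reagents that add atoms: none
Why: The same acetoxonium-directed Friedel–Crafts flavanylation, now at C8 of the upper gallocatechin unit of 13, the position that reacts preferentially in flavan-3-ol nucleophiles (the lower unit has C8 blocked and only the less reactive C6 free), again trans to the 3-acetate (4α).

Step 10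
Reactants: 14 3-O-acetyl-penta-O-benzylgallocatechin-(4α→8)-3-O-acetyl-penta-O-benzylgallocatechin-(4α→8)-tetra-O-benzylcatechin
Product: 15 tetradeca-O-benzyl prodelphinidin C2 (all fourteen phenols benzylated, the three 3-OH groups free)
Conditions: NaOMe (cat.), MeOH–THF, 40 °C
Reagents that add atoms: none
Why: Zemplén transesterification removes the two secondary acetates as methyl acetate; benzyl ethers, interflavan bonds and all stereocentres are stable to catalytic methoxide.

Step 11
Reactants: 15 tetradeca-O-benzyl prodelphinidin C2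
Product: 16 prodelphinidin C2
Conditions: H2 (1 atm), Pd(OH)2/C, THF–MeOH–H2O, rt
Reagents that add atoms: none
Why: Heterogeneous hydrogenolysis cleaves the fourteen benzyl ethers; under these mild neutral conditions the benzylic C2–O1 ring bonds and the interflavan bonds should be retained and no stereocentre is touched.

**Compound list**

1 | 3',4',5'-trihydroxyacetophenone | CC(=O)c1cc(O)c(O)c(O)c1 | starting material
2 | 3',4',5'-tris(benzyloxy)acetophenone | CC(=O)c1cc(OCc2ccccc2)c(OCc2ccccc2)c(OCc2ccccc2)c1 | intermediate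
3 | 2,4,6-trifluorobenzyl bromide | Fc1cc(F)c(CBr)c(F)c1 | starting material
4 | 3-(2,4,6-trifluorophenyl)-1-[3,4,5-tris(benzyloxy)phenyl]propan-1-one | O=C(CCc1c(F)cc(F)cc1F)c1cc(OCc2ccccc2)c(OCc2ccccc2)c(OCc2ccccc2)c1 | intermediate
5 | 2-[3,4,5-tris(benzyloxy)phenyl]-5,7-difluoro-4H-chromene | Fc1cc(F)c2c(c1)OC(c1cc(OCc3ccccc3)c(OCc3ccccc3)c(OCc3ccccc3)c1)=CC2 | intermediate
6 | 5,7-bis(benzyloxy)-2-[3,4,5-tris(benzyloxy)phenyl]-4H-chromene | c1ccc(COc2cc(OCc3ccccc3)c3c(c2)OC(c2cc(OCc4ccccc4)c(OCc4ccccc4)c(OCc4ccccc4)c2)=CC3)cc1 | intermediate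
7 | [(2S,3S)-5,7-bis(benzyloxy)-2-[3,4,5-tris(benzyloxy)phenyl]chroman-3-yl](isopinocampheyl)borane | C[C@H]1[C@H](B[C@H]3Cc4c(OCc5ccccc5)cc(OCc5ccccc5)cc4O[C@@H]3c3cc(OCc4ccccc4)c(OCc4ccccc4)c(OCc4ccccc4)c3)C[C@@H]2C[C@H]1C2(C)C | intermediate
8 | (2R,3S)-5,7,3',4',5'-penta-O-benzylgallocatechin | O[C@H]1Cc2c(OCc3ccccc3)cc(OCc3ccccc3)cc2O[C@@H]1c1cc(OCc2ccccc2)c(OCc2ccccc2)c(OCc2ccccc2)c1 | intermediate
9 | (2R,3S,4S)-5,7-bis(benzyloxy)-4-(2-ethoxyethoxy)-2-[3,4,5-tris(benzyloxy)phenyl]chroman-3-ol | c1ccc(COc2cc(OCc3ccccc3)c3c(c2)O[C@H](c2cc(OCc4ccccc4)c(OCc4ccccc4)c(OCc4ccccc4)c2)[C@@H](O)[C@H]3OCCOCC)cc1 | intermediate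
10 | (2R,3S,4S)-5,7-bis(benzyloxy)-4-(2-ethoxyethoxy)-2-[3,4,5-tris(benzyloxy)phenyl]chroman-3-yl acetate | c1ccc(COc2cc(OCc3ccccc3)c3c(c2)O[C@H](c2cc(OCc4ccccc4)c(OCc4ccccc4)c(OCc4ccccc4)c2)[C@@H](OC(C)=O)[C@H]3OCCOCC)cc1 | intermediate
11 | (+)-catechin | Oc1cc(O)c2c(c1)O[C@H](c1ccc(O)c(O)c1)[C@@H](O)C2 | starting material
12 | 5,7,3',4'-tetra-O-benzyl-(+)-catechin | c1ccc(COc2cc(OCc3ccccc3)c3c(c2)O[C@H](c2ccc(OCc4ccccc4)c(OCc4ccccc4)c2)[C@@H](O)C3)cc1 | intermediate
13 | 3-O-acetyl-5,7,3',4',5'-penta-O-benzylgallocatechin-(4α→8)-5,7,3',4'-tetra-O-benzylcatechin | c1ccc(COc2cc(OCc3ccccc3)c3c(c2)O[C@H](c2cc(OCc4ccccc4)c(OCc4ccccc4)c(OCc4ccccc4)c2)[C@@H](OC(C)=O)[C@@H]3c2c(OCc3ccccc3)cc(OCc3ccccc3)c3c2O[C@H](c2ccc(OCc4ccccc4)c(OCc4ccccc4)c2)[C@@H](O)C3)cc1 | intermediate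
14 | 3-O-acetyl-penta-O-benzylgallocatechin-(4α→8)-3-O-acetyl-penta-O-benzylgallocatechin-(4α→8)-tetra-O-benzylcatechin | c1ccc(COc2cc(OCc3ccccc3)c3c(c2)O[C@H](c2cc(OCc4ccccc4)c(OCc4ccccc4)c(OCc4ccccc4)c2)[C@@H](OC(C)=O)[C@@H]3c2c(OCc3ccccc3)cc(OCc3ccccc3)c3c2O[C@H](c2cc(OCc4ccccc4)c(OCc4ccccc4)c(OCc4ccccc4)c2)[C@@H](OC(C)=O)[C@@H]3c2c(OCc3ccccc3)cc(OCc3ccccc3)c3c2O[C@H](c2ccc(OCc4ccccc4)c(OCc4ccccc4)c2)[C@@H](O)C3)cc1 | intermediate
15 | tetradeca-O-benzyl prodelphinidin C2 | c1ccc(COc2cc(OCc3ccccc3)c3c(c2)O[C@H](c2cc(OCc4ccccc4)c(OCc4ccccc4)c(OCc4ccccc4)c2)[C@@H](O)[C@@H]3c2c(OCc3ccccc3)cc(OCc3ccccc3)c3c2O[C@H](c2cc(OCc4ccccc4)c(OCc4ccccc4)c(OCc4ccccc4)c2)[C@@H](O)[C@@H]3c2c(OCc3ccccc3)cc(OCc3ccccc3)c3c2O[C@H](c2ccc(OCc4ccccc4)c(OCc4ccccc4)c2)[C@@H](O)C3)cc1 | intermediate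
16 | prodelphinidin C2 | Oc1cc(O)c2c(c1)O[C@H](c1cc(O)c(O)c(O)c1)[C@@H](O)[C@@H]2c1c(O)cc(O)c2c1O[C@H](c1cc(O)c(O)c(O)c1)[C@@H](O)[C@@H]2c1c(O)cc(O)c2c1O[C@H](c1ccc(O)c(O)c1)[C@@H](O)C2 | target

**Step count.** Total: 11 steps. Longest linear sequence: 10 steps (steps 1 to 6, then 8 to 11; step 7 is a one-step side branch).

**Steps most likely to fail**

Step 3. The second fluoride exchange may stall, because the ring by then carries two oxygen donors and no further fluorine, and prolonged heating may lead to cleavage of benzyl ethers by attack of benzyloxide at the benzylic carbon. The fallback installs the ring A benzyloxy groups before ring C is built and closes the ring with copper catalysis; it sets out from 2 and comes back at 6, replacing steps 2 and 3. Commercial 1,3-bis(benzyloxy)-5-bromobenzene is formylated under Vilsmeier–Haack conditions (POCl3, DMF) to 2,4-bis(benzyloxy)-6-bromobenzaldehyde F2. Reduction with NaBH4 gives [2,4-bis(benzyloxy)-6-bromophenyl]methanol F3, and PBr3 gives 1,5-bis(benzyloxy)-3-bromo-2-(bromomethyl)benzene F4. The potassium enolate of 2 is alkylated with F4 to 3-[2,4-bis(benzyloxy)-6-bromophenyl]-1-[3,4,5-tris(benzyloxy)phenyl]propan-1-one F5. Intramolecular enolate O-arylation (CuI, 1,10-phenanthroline, Cs2CO3, toluene, 110 °C) then gives 6.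

Step 2. Proton exchange between the enolate and the first-formed ketone may lead to double benzylation, and a slow ring closure may allow intermolecular side reactions. The fallback forms C3–C4 by condensation instead of alkylation; it sets out from 2 and comes back at 4. Acid-mediated Claisen–Schmidt condensation of 2 with 2,4,6-trifluorobenzaldehyde (SOCl2, EtOH) gives (E)-3-(2,4,6-trifluorophenyl)-1-[3,4,5-tris(benzyloxy)phenyl]prop-2-en-1-one F1. Conjugate reduction with catalytic [(Ph3P)CuH]6 and polymethylhydrosiloxane gives ketone 4, which is isolated and cyclised to 5 with KN(SiMe3)2 in DMPU at 65 °C as in the second stage of step 2.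

Step 4. Enantiofacial discrimination by the chiral borane may be insufficient, and the β-aryloxy borane may undergo β-elimination with ring opening if the temperature rises. The fallback replaces reagent control by resolution; it sets out from 6 and comes back at 8. Hydroboration with BH3·SMe2 at 0 °C gives the racemic trans-configured flavan-3-ylborane F6, and NaOH/H2O2 gives racemic trans-5,7,3',4',5'-penta-O-benzylgallocatechin F7. Esterification with (S)-2-methoxy-2-phenylacetic acid (DCC, DMAP) gives the (2R,3S)-configured ester F8 and its (2S,3R)-configured diastereomer F9, which are separated by chromatography. Saponification of F8 (K2CO3, MeOH–THF) gives 8.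

**Further compounds**

F1 | step 2 | (E)-3-(2,4,6-trifluorophenyl)-1-[3,4,5-tris(benzyloxy)phenyl]prop-2-en-1-one | O=C(/C=C/c1c(F)cc(F)cc1F)c1cc(OCc2ccccc2)c(OCc2ccccc2)c(OCc2ccccc2)c1
F2 | step 3 | 2,4-bis(benzyloxy)-6-bromobenzaldehyde | O=Cc1c(Br)cc(OCc2ccccc2)cc1OCc1ccccc1
F3 | step 3 | [2,4-bis(benzyloxy)-6-bromophenyl]methanol | OCc1c(Br)cc(OCc2ccccc2)cc1OCc1ccccc1
F4 | step 3 | 1,5-bis(benzyloxy)-3-bromo-2-(bromomethyl)benzene | BrCc1c(Br)cc(OCc2ccccc2)cc1OCc1ccccc1
F5 | step 3 | 3-[2,4-bis(benzyloxy)-6-bromophenyl]-1-[3,4,5-tris(benzyloxy)phenyl]propan-1-one | O=C(CCc1c(Br)cc(OCc2ccccc2)cc1OCc1ccccc1)c1cc(OCc2ccccc2)c(OCc2ccccc2)c(OCc2ccccc2)c1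
F6 | step 4 | racemic trans-[5,7-bis(benzyloxy)-2-[3,4,5-tris(benzyloxy)phenyl]chroman-3-yl]borane | B[C@H]1Cc2c(OCc3ccccc3)cc(OCc3ccccc3)cc2O[C@@H]1c1cc(OCc2ccccc2)c(OCc2ccccc2)c(OCc2ccccc2)c1.B[C@@H]1Cc2c(OCc3ccccc3)cc(OCc3ccccc3)cc2O[C@H]1c1cc(OCc2ccccc2)c(OCc2ccccc2)c(OCc2ccccc2)c1
F7 | step 4 | racemic trans-5,7,3',4',5'-penta-O-benzylgallocatechin | O[C@H]1Cc2c(OCc3ccccc3)cc(OCc3ccccc3)cc2O[C@@H]1c1cc(OCc2ccccc2)c(OCc2ccccc2)c(OCc2ccccc2)c1.O[C@@H]1Cc2c(OCc3ccccc3)cc(OCc3ccccc3)cc2O[C@H]1c1cc(OCc2ccccc2)c(OCc2ccccc2)c(OCc2ccccc2)c1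
F8 | step 4 | (2R,3S)-5,7-bis(benzyloxy)-2-[3,4,5-tris(benzyloxy)phenyl]chroman-3-yl (S)-2-methoxy-2-phenylacetate | CO[C@H](C(=O)O[C@H]1Cc2c(OCc3ccccc3)cc(OCc3ccccc3)cc2O[C@@H]1c1cc(OCc2ccccc2)c(OCc2ccccc2)c(OCc2ccccc2)c1)c1ccccc1
F9 | step 4 | (2S,3R)-5,7-bis(benzyloxy)-2-[3,4,5-tris(benzyloxy)phenyl]chroman-3-yl (S)-2-methoxy-2-phenylacetate | CO[C@H](C(=O)O[C@@H]1Cc2c(OCc3ccccc3)cc(OCc3ccccc3)cc2O[C@H]1c1cc(OCc2ccccc2)c(OCc2ccccc2)c(OCc2ccccc2)c1)c1ccccc1
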